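**Plan**

- Numbering follows longipinane: C1 ketone, C2, C3 (CHMe), C4, C5, C6 (CMe2), C7 and C9 (acyloxy carbons), C8, C10 (quaternary C–Me), C11. Rings: cyclohexanone C11–C1–C2–C3–C4–C5, cycloheptane C5–C6–C7–C8–C9–C10–C11, cyclobutane C4–C5–C11–C10.
- Retrosynthesis: the two angelate C–O bonds are cut first, then C9–H (back to a C9 ketone), then C10–C4 (cyclobutane), then C8–C9 (seven-membered ring), and last C11–allyl, C5–C6 and C3–CH3 on a quinone monoketal.
- Enabling feature: C10 stands between the C9 carbonyl and the six-membered-ring carbon C4, 1,3 to it across the cis C5–C11 fusion. A C9 ketone therefore makes C10 an enolate carbon that can bond to C4 and complete the four-membered ring.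
- Forward order: six-membered ring (three C–C bonds on 4,4-dimethoxycyclohexadienone), then the seven-membered ring by aldol (C8–C9), then the cyclobutane by hydride-triggered enolate alkylation, then redox adjustment and esterification.
- Stereochemistry: C3 from a Cu/phosphoramidite-catalysed conjugate addition; C5 and C11 relayed from C3 (trans Michael addition, equilibration beside the ketal); C4 by hydride reduction followed by Mitsunobu inversion; C7 by Corey–Bakshi–Shibata reduction; C10 and the final C4 configuration in the key step; C9 by hydroxyl-directed reduction.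

Key step: step 15

Remark: the (S,R,R)-phosphoramidite of step 1 is assumed to deliver the (5R)-enone 2; if the sense of induction is the opposite, the (R,S,S)-antipode is used and nothing else changes.

Remark: the C9 carbinol centre of 19–22 is carried as both epimers; this is without consequence because C9 becomes a ketone in step 13.

**Route**

Step 1
Reactants: 1 4,4-dimethoxycyclohexa-2,5-dien-1-one
Product: 2 (5R)-4,4-dimethoxy-5-methylcyclohex-2-en-1-one
Conditions: Me2Zn, Cu(OTf)2 (cat.), (S)-BINOL N,N-bis[(R)-1-phenylethyl]phosphoramidite (cat.), toluene, −25 °C; aq. NH4Cl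
Reagents that add atoms: dimethylzinc, C[Zn]C
Why: Copper-catalysed enantioselective conjugate addition of a dialkylzinc to a prochiral 4,4-dialkoxycyclohexadienone is a known desymmetrisation; the chiral copper–phosphoramidite complex selects one enantiotopic face of the enone and so sets the C3 methyl centre.

Step 2
Reactants: 2 (5R)-4,4-dimethoxy-5-methylcyclohex-2-en-1-one; 3 2-methylpropanenitrile (isobutyronitrile); 4 3-bromoprop-1-ene (allyl bromide)
Product: 7 2-allyl-3-(2-cyanopropan-2-yl)-4,4-dimethoxy-5-methylcyclohexan-1-one (allyl cis to cyanoisopropyl; methyl trans to cyanoisopropyl), via lithium enolate 5 (not isolated), via trans-allyl ketone 6 (not isolated)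
Conditions: LiN(iPr)2, 3, THF, −78 °C; 2, DMPU, −78 → −20 °C; 4, −78 → 0 °C; aq. NH4Cl; crude product, DBU (cat.), toluene, 23 °C
Reagents that add atoms: none
Why: Michael addition of the lithiated tertiary nitrile should occur at the β-carbon beside the ketal and trans to the C3 methyl (axial attack anti to the 5-substituent of the cyclohexenone), the regiodefined enolate 5 is C-allylated, and base equilibration at the enolisable C11 should end at the cis isomer, in which the cyanoisopropyl group is axial beside the ketal carbon and the allyl group equatorial, whereas the trans isomer needs either a syn-axial allyl/methoxy pair or the tert-alkyl group gauche to both methoxy groups.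

Step 3
Reactants: 7 2-allyl-3-(2-cyanopropan-2-yl)-4,4-dimethoxy-5-methylcyclohexan-1-one
Product: 8 2-allyl-3-(2-cyanopropan-2-yl)-5-methylcyclohexane-1,4-dione (relative configuration as in 7)
Conditions: 1 M HCl, THF, 0 °C
Reagents that add atoms: water, O
Why: Acid-catalysed hydrolysis of the strained, doubly flanked dimethyl ketal should be fast at 0 °C, where the α-stereocentres of the 1,4-dione (C3, C5, C11) are not expected to epimerise.

Step 4
Reactants: 8 2-allyl-3-(2-cyanopropan-2-yl)-5-methylcyclohexane-1,4-dione
Product: 9 2-(6-allyl-9-methyl-8-oxo-1,4-dioxaspiro[4.5]decan-7-yl)-2-methylpropanenitrile (C1 dioxolane; C4 ketone)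
Conditions: (Me3SiOCH2)2, Me3SiOTf (cat.), CH2Cl2, −78 °C
Reagents that add atoms: 1,2-bis(trimethylsilyloxy)ethane, C[Si](C)(C)OCCO[Si](C)(C)C
Why: Noyori ketalisation is kinetic and should take place only at the C1 carbonyl, which has a CH2 neighbour, and not at the C4 carbonyl flanked by two branched carbons; at −78 °C the enolisable C11 centre should stay untouched.

Step 5
Reactants: 9 2-(6-allyl-9-methyl-8-oxo-1,4-dioxaspiro[4.5]decan-7-yl)-2-methylpropanenitrile
Product: 10 2-(6-allyl-8-hydroxy-9-methyl-1,4-dioxaspiro[4.5]decan-7-yl)-2-methylpropanenitrile (C4 hydroxyl cis to the C5 cyanoisopropyl group; trans to the C3 methyl)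
Conditions: LiBH(sec-Bu)3, THF, −78 → −40 °C; aq. NH4Cl
Reagents that add atoms: none
Why: The bulky trialkylborohydride should reach the C4 carbonyl only from the face opposite the C5 cyanoisopropyl and C11 allyl groups (that face is blocked in either chair), which places the carbinol oxygen cis to the C5 branch; nitrile, dioxolane and alkene are inert to this reagent.

Step 6
Reactants: 10 2-(6-allyl-8-hydroxy-9-methyl-1,4-dioxaspiro[4.5]decan-7-yl)-2-methylpropanenitrile
Product: 11 6-allyl-7-(2-cyanopropan-2-yl)-9-methyl-1,4-dioxaspiro[4.5]decan-8-yl formate (formyloxy trans to the C5 branch; cis to the C3 methyl)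
Conditions: HCO2H, PPh3, diisopropyl azodicarboxylate, THF, 0 → 23 °C
Reagents that add atoms: formic acid, O=CO
Why: Mitsunobu reaction with formic acid, the smallest acidic pronucleophile, inverts C4 by SN2 attack from the same open face that the hydride used, so the oxygen ends trans to the C5 and C11 branches and cis to the C3 methyl.

Step 7
Reactants: 11 6-allyl-7-(2-cyanopropan-2-yl)-9-methyl-1,4-dioxaspiro[4.5]decan-8-yl formate
Product: 13 3-(6-allyl-8-hydroxy-9-methyl-1,4-dioxaspiro[4.5]decan-7-yl)-3-methylbutan-2-one (C4 hydroxyl cis to the C3 methyl), via dilithio ketimine alkoxide 12 (not isolated)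
Conditions: MeLi, Et2O, −78 → 0 °C; then AcOH/NaOAc buffer (pH 5), THF–H2O, 23 °C
Reagents that add atoms: methyllithium, [Li]C; water, O
Why: Methyllithium adds once to the tertiary nitrile (no α-hydrogen) to give the N-lithio ketimine, which is hydrolysed to the C7 methyl ketone at a pH the dioxolane survives, and the same reagent cleaves the formate to the free C4 carbinol without touching its configuration.

Step 8
Reactants: 13 3-(6-allyl-8-hydroxy-9-methyl-1,4-dioxaspiro[4.5]decan-7-yl)-3-methylbutan-2-one
Product: 14 6-allyl-9-methyl-7-(2-methyl-3-oxobutan-2-yl)-1,4-dioxaspiro[4.5]decan-8-yl 4-methylbenzenesulfonate (tosylate cis to the C3 methyl; trans to the C5 and C11 branches)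
Conditions: TsCl, DMAP, pyridine, 40 °C
Reagents that add atoms: p-toluenesulfonyl chloride, Cc1ccc(cc1)S(Cl)(=O)=O
Why: Sulfonylation of a secondary alcohol takes place at oxygen with retention, which puts the leaving group on the face opposite the two carbon branches.

Step 9
Reactants: 14 6-allyl-9-methyl-7-(2-methyl-3-oxobutan-2-yl)-1,4-dioxaspiro[4.5]decan-8-yl 4-methylbenzenesulfonate
Product: 16 2-[9-methyl-7-(2-methyl-3-oxobutan-2-yl)-8-(tosyloxy)-1,4-dioxaspiro[4.5]decan-6-yl]acetaldehyde, via ozonide 15 (not isolated)
Conditions: O3, CH2Cl2, −78 °C; PPh3, −78 → 23 °C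
Reagents that add atoms: ozone, [O-][O+]=O
Why: Ozonolysis with reductive work-up cleaves the only C=C bond and gives the aldehyde that becomes C9, with C10 as its α-carbon.

Step 10
Reactants: 16 2-[9-methyl-7-(2-methyl-3-oxobutan-2-yl)-8-(tosyloxy)-1,4-dioxaspiro[4.5]decan-6-yl]acetaldehyde
Product: 17 2-[9-methyl-7-(2-methyl-3-oxobutan-2-yl)-8-(tosyloxy)-1,4-dioxaspiro[4.5]decan-6-yl]prop-2-enal
Conditions: aq. CH2O, pyrrolidine (cat.), EtCO2H (cat.), iPrOH, 45 °C
Reagents that add atoms: formaldehyde, C=O
Why: Amine-catalysed Mannich condensation with formaldehyde followed by β-elimination (α-methylenation of aldehydes) is regiospecific here because C10 is the only α-carbon of the aldehyde and the hindered methyl ketone is far less prone to enamine formation.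

Step 11
Reactants: 17 2-[9-methyl-7-(2-methyl-3-oxobutan-2-yl)-8-(tosyloxy)-1,4-dioxaspiro[4.5]decan-6-yl]prop-2-enal
Product: 20 cis-fused bicyclic ketone (4,10-seco-longipinane skeleton; longipinane locants): 1,1-ethylenedioxy; 4-tosyloxy; 7-oxo; 9-trimethylsilyloxy (both C9 epimers); 10-methylene, via lithium enolate 18 (not isolated), via lithium aldolate 19 (not isolated)
Conditions: LiN(SiMe3)2, THF, −78 °C; then Me3SiCl, −78 → 0 °C
Reagents that add atoms: chlorotrimethylsilane, C[Si](C)(C)Cl
Why: The C8 methyl is the only enolisable position of the ketone (C6 is quaternary) and the α-methylene aldehyde cannot enolise, so the enolate should undergo the intramolecular aldol addition (1,2) that closes the seven-membered ring, helped by the gem-dimethyl group and the cis arrangement of the two side chains, while at −78 °C the hindered secondary tosylate is not alkylated; silylation of the aldolate blocks retro-aldol cleavage.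

Step 12
Reactants: 20 cis-fused bicyclic silyl ether ketone
Product: 22 cis-fused bicyclic diol: 1,1-ethylenedioxy; 4-tosyloxy; (7R)-7-hydroxy; 9-hydroxy (both C9 epimers); 10-methylene, via silyl ether alcohol 21 (not isolated)
Conditions: (S)-Me-CBS oxazaborolidine [(S)-1-methyl-3,3-diphenyltetrahydro-1H,3H-pyrrolo[1,2-c][1,3,2]oxazaborole] (cat.), catecholborane, toluene, −78 → −40 °C; then K2CO3 (cat.), MeOH, 0 °C
Reagents that add atoms: none
Why: Corey–Bakshi–Shibata reduction is reagent-controlled: with the quaternary C6 as the large and the C8 methylene as the small substituent the (S)-catalyst should give the (7R)-carbinol, which is also the product of attack on the convex face of the cis-fused bicycle; brief methanolysis at 0 °C then frees the C9 hydroxyl under conditions too mild to displace the hindered tosylate.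

Step 13
Reactants: 22 cis-fused bicyclic diol
Product: 23 cis-fused bicyclic hydroxy enone: 1,1-ethylenedioxy; 4-tosyloxy; (7R)-7-hydroxy; 9-oxo; 10-methylene
Conditions: MnO2, CH2Cl2, 23 °C
Reagents that add atoms: none
Why: MnO2 oxidises allylic alcohols chemoselectively, so only the C9 carbinol beside the exocyclic alkene should be converted (into the α-methylene ketone) while the saturated, neopentyl C7 carbinol stays.

Step 14
Reactants: 23 cis-fused bicyclic hydroxy enone
Product: 24 cis-fused bicyclic enone: 1,1-ethylenedioxy; 4-tosyloxy; (7R)-7-triethylsilyloxy; 9-oxo; 10-methylene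
Conditions: Et3SiOTf (1.1 equiv), 2,6-lutidine, CH2Cl2, −78 °C
Reagents that add atoms: triethylsilyl trifluoromethanesulfonate, CC[Si](CC)(CC)OS(=O)(=O)C(F)(F)F
Why: A silyl triflate with 2,6-lutidine silylates even hindered secondary alcohols, and the silyl ether prevents both retro-aldol opening of the β-hydroxy ketone and attack of the C7 oxygen on C4 under the basic conditions of the next step.

Step 15
Reactants: 24 cis-fused bicyclic enone with C4 tosylate
Product: 26 tricyclic ketone: 1,1-ethylenedioxy-7-(triethylsilyloxy)longipinan-9-one, via lithium enolate 25 (not isolated)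
Conditions: LiBH(sec-Bu)3 (1.05 equiv), THF, −78 °C; then 23 °C
Reagents that add atoms: none
Why: Hydride from LiBH(sec-Bu)3 adds 1,4 to the exocyclic methylene of the C9 enone, so the only enolate formed is the tetrasubstituted C9–C10 enolate (C8 is never deprotonated and, with C1 masked, C11 cannot enolise); C10 then displaces the C4 tosylate in an intramolecular SN2 reaction. The closest known reaction type is the reductive alkylation of α,β-unsaturated ketones with trialkylborohydrides, joined to the intramolecular ketone-enolate alkylation that builds the four-membered ring of pinane-type bicyclo[3.1.1]heptanes from 1,3-related keto sulfonates. The cyclobutane C4–C5–C11–C10 closes in the 4-exo-tet mode. C10 is set by the cis ring fusion, since the enolate carbon held axially on C11 can reach C4 with one face only, and C4 is set by inversion of the tosylate, which steps 6 and 8 placed trans to C10 and cis to the C3 methyl. The step needs 1,4- over 1,2-reduction (secured by the unhindered CH2 terminus and the bulky hydride), C- over O-alkylation (the seven-membered ring holds the enolate oxygen away from C4) and an anti arrangement of C10 and the leaving group (secured by the chair with the C6 branch equatorial, C10 axial and the tosylate equatorial). Only a slight excess of the hydride is used so that the C9 ketone of the product is not reduced after the ring closure.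

Step 16
Reactants: 26 1,1-ethylenedioxy-7-(triethylsilyloxy)longipinan-9-one
Product: 27 (7R)-7-hydroxylongipinane-1,9-dione
Conditions: 1 M HCl, THF, 23 °C
Reagents that add atoms: water, O
Why: Aqueous acid hydrolyses both the triethylsilyl ether and the dioxolane; C11 is a ring-fusion carbon of the rigid tricycle and cannot epimerise.

Step 17
Reactants: 27 (7R)-7-hydroxylongipinane-1,9-dione
Product: 28 (7R,9R)-7,9-dihydroxylongipinan-1-one (anti-1,3-diol)
Conditions: Me4NBH(OAc)3, MeCN/AcOH, −40 → −20 °C
Reagents that add atoms: none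
Why: In the Evans–Saksena reduction the C7 hydroxyl exchanges an acetate on boron and delivers hydride intramolecularly to C9, which should give the anti-1,3-diol, while the C1 ketone, with no hydroxyl within reach, is not reduced by the acetoxyborohydride.

Step 18
Reactants: 28 (7R,9R)-7,9-dihydroxylongipinan-1-one; 29 angelic acid [(Z)-2-methylbut-2-enoic acid]
Product: 30 (7R,9R)-7,9-bis(angeloyloxy)longipinan-1-one (CNP0283599.1)
Conditions: 29 (6 equiv), 2,4,6-Cl3C6H2COCl (6 equiv), Et3N, toluene, 23 °C; then 28, 80 °C
Reagents that add atoms: angelic acid (second equivalent of 29, for the second ester group), C/C=C(/C)C(=O)O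
Why: Two molecules of the acid are consumed, one per hydroxyl group: the Yamaguchi-type mixed anhydride of angelic acid, made beforehand in the flask and used in excess, should acylate both hindered secondary alcohols at its unhindered angeloyl carbonyl in hot toluene without a nucleophilic catalyst, conditions under which (Z)-to-(E) isomerisation to the tiglate is not expected.

**Compound list**

1 | 4,4-dimethoxycyclohexa-2,5-dien-1-one | COC1(OC)C=CC(=O)C=C1 | starting material
2 | (5R)-4,4-dimethoxy-5-methylcyclohex-2-en-1-one | O=C1C=CC(OC)(OC)[C@H](C)C1 | intermediate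
3 | 2-methylpropanenitrile (isobutyronitrile) | CC(C)C#N | starting material
4 | 3-bromoprop-1-ene (allyl bromide) | C=CCBr | starting material
5 | lithium 3-(2-cyanopropan-2-yl)-4,4-dimethoxy-5-methylcyclohex-1-en-1-olate, cyanoisopropyl trans to methyl (not isolated) | C1=C(O[Li])C[C@@H](C)C(OC)(OC)[C@@H]1C(C)(C)C#N | intermediate
6 | 2-allyl-3-(2-cyanopropan-2-yl)-4,4-dimethoxy-5-methylcyclohexan-1-one, allyl trans to cyanoisopropyl, C11 epimer of 7 (not isolated) | C=CC[C@@H]1[C@H](C(OC)(OC)[C@H](C)CC1=O)C(C)(C)C#N | intermediate
7 | 2-allyl-3-(2-cyanopropan-2-yl)-4,4-dimethoxy-5-methylcyclohexan-1-one, allyl cis to cyanoisopropyl, methyl trans to cyanoisopropyl | C=CC[C@H]1[C@H](C(OC)(OC)[C@H](C)CC1=O)C(C)(C)C#N | intermediate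
8 | 2-allyl-3-(2-cyanopropan-2-yl)-5-methylcyclohexane-1,4-dione, configuration as in 7 | C=CC[C@H]1[C@H](C(=O)[C@H](C)CC1=O)C(C)(C)C#N | intermediate
9 | 2-(6-allyl-9-methyl-8-oxo-1,4-dioxaspiro[4.5]decan-7-yl)-2-methylpropanenitrile | C=CC[C@H]1[C@H](C(=O)[C@H](C)CC12OCCO2)C(C)(C)C#N | intermediate
10 | 2-(6-allyl-8-hydroxy-9-methyl-1,4-dioxaspiro[4.5]decan-7-yl)-2-methylpropanenitrile, hydroxyl cis to the cyanoisopropyl group and trans to methyl | C=CC[C@H]1[C@H]([C@@H](O)[C@H](C)CC12OCCO2)C(C)(C)C#N | intermediate
11 | 6-allyl-7-(2-cyanopropan-2-yl)-9-methyl-1,4-dioxaspiro[4.5]decan-8-yl formate, formyloxy trans to the cyanoisopropyl group and cis to methyl | C=CC[C@H]1[C@H]([C@H](OC=O)[C@H](C)CC12OCCO2)C(C)(C)C#N | intermediate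
12 | lithium alkoxide N-lithio ketimine formed from 11 and methyllithium (not isolated) | C=CC[C@H]1[C@H]([C@H](O[Li])[C@H](C)CC12OCCO2)C(C)(C)C(C)=N[Li] | intermediate
13 | 3-(6-allyl-8-hydroxy-9-methyl-1,4-dioxaspiro[4.5]decan-7-yl)-3-methylbutan-2-one, hydroxyl cis to methyl | C=CC[C@H]1[C@H]([C@H](O)[C@H](C)CC12OCCO2)C(C)(C)C(C)=O | intermediate
14 | 6-allyl-9-methyl-7-(2-methyl-3-oxobutan-2-yl)-1,4-dioxaspiro[4.5]decan-8-yl 4-methylbenzenesulfonate | C=CC[C@H]1[C@H]([C@H](OS(=O)(=O)c2ccc(C)cc2)[C@H](C)CC13OCCO3)C(C)(C)C(C)=O | intermediate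
15 | 1,2,4-trioxolane (ozonide) of the allyl group of 14 (not isolated) | C1(C[C@H]2[C@H]([C@H](OS(=O)(=O)c3ccc(C)cc3)[C@H](C)CC24OCCO4)C(C)(C)C(C)=O)OCOO1 | intermediate
16 | 2-[9-methyl-7-(2-methyl-3-oxobutan-2-yl)-8-(tosyloxy)-1,4-dioxaspiro[4.5]decan-6-yl]acetaldehyde | O=CC[C@H]1[C@H]([C@H](OS(=O)(=O)c2ccc(C)cc2)[C@H](C)CC13OCCO3)C(C)(C)C(C)=O | intermediate
17 | 2-[9-methyl-7-(2-methyl-3-oxobutan-2-yl)-8-(tosyloxy)-1,4-dioxaspiro[4.5]decan-6-yl]prop-2-enal | O=CC(=C)[C@H]1[C@H]([C@H](OS(=O)(=O)c2ccc(C)cc2)[C@H](C)CC13OCCO3)C(C)(C)C(C)=O | intermediate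
18 | lithium enolate of the methyl ketone of 17, C7–C8 enolate (not isolated) | O=CC(=C)[C@H]1[C@H]([C@H](OS(=O)(=O)c2ccc(C)cc2)[C@H](C)CC13OCCO3)C(C)(C)C(=C)O[Li] | intermediate
19 | lithium C9 aldolate of the cis-fused bicyclic C7 ketone, both C9 epimers (not isolated) | O=C1CC(O[Li])C(=C)[C@H]2[C@H]([C@H](OS(=O)(=O)c3ccc(C)cc3)[C@H](C)CC24OCCO4)C1(C)C | intermediate
20 | cis-fused bicyclic ketone (4,10-seco-longipinane, longipinane locants): 1,1-ethylenedioxy, 4-tosyloxy, 7-oxo, 9-trimethylsilyloxy (both C9 epimers), 10-methylene | O=C1CC(O[Si](C)(C)C)C(=C)[C@H]2[C@H]([C@H](OS(=O)(=O)c3ccc(C)cc3)[C@H](C)CC24OCCO4)C1(C)C | intermediate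
21 | (7R)-7-hydroxy-9-trimethylsilyloxy analogue of 20, both C9 epimers (not isolated) | O[C@@H]1CC(O[Si](C)(C)C)C(=C)[C@H]2[C@H]([C@H](OS(=O)(=O)c3ccc(C)cc3)[C@H](C)CC24OCCO4)C1(C)C | intermediate
22 | cis-fused bicyclic diol: 1,1-ethylenedioxy, 4-tosyloxy, (7R)-7-hydroxy, 9-hydroxy (both C9 epimers), 10-methylene | O[C@@H]1CC(O)C(=C)[C@H]2[C@H]([C@H](OS(=O)(=O)c3ccc(C)cc3)[C@H](C)CC24OCCO4)C1(C)C | intermediate
23 | cis-fused bicyclic hydroxy enone: 1,1-ethylenedioxy, 4-tosyloxy, (7R)-7-hydroxy, 9-oxo, 10-methylene | O[C@@H]1CC(=O)C(=C)[C@H]2[C@H]([C@H](OS(=O)(=O)c3ccc(C)cc3)[C@H](C)CC24OCCO4)C1(C)C | intermediate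
24 | cis-fused bicyclic enone, precursor of the key step: 1,1-ethylenedioxy, 4-tosyloxy (cis to the C3 methyl), (7R)-7-triethylsilyloxy, 9-oxo, 10-methylene | CC[Si](CC)(CC)O[C@@H]1CC(=O)C(=C)[C@H]2[C@H]([C@H](OS(=O)(=O)c3ccc(C)cc3)[C@H](C)CC24OCCO4)C1(C)C | intermediate
25 | lithium C9–C10 enolate formed by 1,4-hydride addition to 24 (not isolated) | CC[Si](CC)(CC)O[C@@H]1CC(O[Li])=C(C)[C@H]2[C@H]([C@H](OS(=O)(=O)c3ccc(C)cc3)[C@H](C)CC24OCCO4)C1(C)C | intermediate
26 | 1,1-ethylenedioxy-7-(triethylsilyloxy)longipinan-9-one, product of the key step | CC[Si](CC)(CC)O[C@@H]1CC(=O)[C@]2(C)[C@@H]3[C@@H]([C@H]2C4(OCCO4)C[C@H]3C)C1(C)C | intermediate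
27 | (7R)-7-hydroxylongipinane-1,9-dione | O[C@@H]1CC(=O)[C@]2(C)[C@@H]3[C@@H]([C@H]2C(=O)C[C@H]3C)C1(C)C | intermediate
28 | (7R,9R)-7,9-dihydroxylongipinan-1-one | O[C@@H]1C[C@@H](O)[C@]2(C)[C@@H]3[C@@H]([C@H]2C(=O)C[C@H]3C)C1(C)C | intermediate
29 | angelic acid, (Z)-2-methylbut-2-enoic acid | C/C=C(/C)C(=O)O | starting material
30 | (7R,9R)-7,9-bis(angeloyloxy)longipinan-1-one, CNP0283599.1 | C/C=C(/C)C(=O)O[C@@H]1C[C@@H](OC(=O)/C(C)=C\C)[C@]2(C)[C@@H]3[C@@H]([C@H]2C(=O)C[C@H]3C)C1(C)C | target

**Step count and risks**

Total step count: 18. Longest linear sequence: 18 steps (1 → 30).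

Steps most likely to fail:

Step 6 (Mitsunobu inversion at C4). The process at risk is elimination from the activated alkoxyphosphonium at a carbinol flanked by two branched carbons outrunning substitution, or the activation not taking place at all. The fallback sets out from 10: the alcohol is converted with Tf2O and pyridine in CH2Cl2 at −20 °C into the C4 triflate F1, a discrete and far better leaving group. F1 is then displaced with HCO2Cs and 18-crown-6 in toluene/DMF, a sulfonate displacement with inversion of the kind used for hindered ring carbinols in carbohydrate chemistry. This gives formate 11, where the route is rejoined.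

Step 2 (Michael addition, allylation and equilibration). The process most at risk is the C-allylation of the hindered lithium enolate, which may be outrun by proton transfer between enolate and product, with loss of regiocontrol and over-allylation. The fallback sets out from 2: the conjugate addition is run as in step 2, and the lithium enolate is then quenched with Me3SiCl/Et3N at −78 °C in place of allyl bromide, which gives the trimethylsilyl enol ether F2, and this is isolated. F2 is then allylated under neutral conditions with allyl methyl carbonate and Pd2(dba)3/dppe (zerovalent palladium; Tsuji allylation through the π-allyl complex). The allyl ketones obtained are equilibrated with DBU as in step 2, so the route is rejoined at 7.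

Step 11 (seven-membered aldol closure). The process at risk is a slow or reversible ring closure, so that the lithium enolate is lost to proton transfer or to conjugate addition to the α-methylene aldehyde. The fallback sets out from 17: LiN(SiMe3)2 with Me3SiCl already present gives the silyl enol ether F3, and NBS converts it into the bromomethyl ketone F4. SmI2 in THF at −78 °C then effects a reductive, Reformatsky-type cyclisation; the samarium enolate can only form at C8, and this reaction is well established for medium rings. The samarium aldolate is silylated with Me3SiCl, which rejoins the route at 20.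

Further compounds
F1 | step 6 | C4 triflate of 10: 6-allyl-7-(2-cyanopropan-2-yl)-9-methyl-1,4-dioxaspiro[4.5]decan-8-yl trifluoromethanesulfonate, sulfonate cis to the cyanoisopropyl group | C=CC[C@H]1[C@H]([C@@H](OS(=O)(=O)C(F)(F)F)[C@H](C)CC12OCCO2)C(C)(C)C#N
F2 | step 2 | trimethylsilyl enol ether of the Michael adduct: 2-[2,2-dimethoxy-3-methyl-5-(trimethylsilyloxy)cyclohex-5-en-1-yl]-2-methylpropanenitrile, cyanoisopropyl trans to methyl | C1=C(O[Si](C)(C)C)C[C@@H](C)C(OC)(OC)[C@@H]1C(C)(C)C#N
F3 | step 11 | trimethylsilyl enol ether of the methyl ketone of 17 | O=CC(=C)[C@H]1[C@H]([C@H](OS(=O)(=O)c2ccc(C)cc2)[C@H](C)CC13OCCO3)C(C)(C)C(=C)O[Si](C)(C)C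
F4 | step 11 | bromomethyl ketone derived from 17 | O=CC(=C)[C@H]1[C@H]([C@H](OS(=O)(=O)c2ccc(C)cc2)[C@H](C)CC13OCCO3)C(C)(C)C(=O)CBr
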